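1. Numbering: the furofuran core is C1(guaiacyl)–O2–C3–C3a–C4(benzofuranyl)–O5–C6–C6a. Ring A = C1, O2, C3, C3a, C6a. Ring B = C4, O5, C6, C6a, C3a. Ring C = O1', C2', C3', C3a', C7a' of the dihydrobenzofuran. The target is the endo,endo (all-cis) furofuran with a cis ring C, so all its relative relations are contra-thermodynamic.
2. Retrosynthetic cuts, in order: three O–Si bonds; C6–H (from a C6 methyl acetal); C1–C6a and C1–O2 of ring A (vanillin acetal + dihydrofuranylmethanol); C4–C3a of ring B (aryl vinyl oxirane); C4–C6 and O5–C6 of that oxirane (aldehyde + 4-bromocrotonoyl unit C6–C6a–C3a–C3); C2'–C3' of ring C (carbenoid C–H insertion); C3a'–C3' and O1'–C2' (5-iodovanillin, ethyl diazoacetate, a vanillyl alcohol).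
3. Enabling feature: in ring B, O5 lies between the aryl-bearing C4 and C6, and the C4 aryl group is cis to the C3 branch on C3a. At the C6=C6a enol ether level, the array C4–O5–C6=C6a–C3a is the closed form of a vinyl carbonyl ylide. Ring B can therefore grow from the three-membered ring C4–O5–C6 by taking in C6a and C3a of an enoyl group.
4. Forward order: ring C, then the oxirane, then ring B (three- to five-membered ring expansion), then ring A, then C6 deoxygenation and desilylation. All three aryl units come from vanillin or 5-iodovanillin.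
5. Stereochemistry: C2'/C3' (cis, absolute) come from a chiral dirhodium carboxylate. The C4/C3a cis relation comes from the disrotatory closure and its absolute sense from a camphorsultam on the C3 carbonyl. C6a comes from the tether (cis fusion) and C1 (endo aryl) from kinetic oxocarbenium closure.
6. Helpers, removed later: the sultam and the C3 carbonyl level (step 13), the C6=C6a double bond (step 14), the C6 methoxy group (step 15), and the silyl ethers (step 16).

Key step: step 12

Abbreviations: TIPS = triisopropylsilyl; ArG = 3-methoxy-4-(triisopropylsilyloxy)phenyl; Bzf = (2S,3S)-7-methoxy-2-ArG-3-(triisopropylsilyloxymethyl)-2,3-dihydro-1-benzofuran-5-yl (2,3-cis); Rh2(R-PTTL)4 = dirhodium tetrakis[N-phthaloyl-(R)-tert-leucinate].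
Assumption: the sense of induction of Rh2(R-PTTL)4 (step 6) is assigned by analogy with simpler substrates; the catalyst is sold in either antipode, so a reversed sense would change only which antipode is bought. Both sultam antipodes are sold too; whichever gives 19 (step 12) is meant.

Step 1
Reactants: 1 vanillin
Product: 2 3-methoxy-4-(triisopropylsilyloxy)benzaldehyde
Conditions: TIPSCl, imidazole, DMF, rt
Reagents that add atoms: chlorotriisopropylsilane, CC(C)[Si](Cl)(C(C)C)C(C)C
Why: Silyl ether formation at the only OH group, the hindered aryl silyl ether being chosen because it stands hydride, amide base, 180 °C and short contact with Lewis acids and leaves with fluoride under near-neutral conditions.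

Step 2
Reactants: 2 3-methoxy-4-(triisopropylsilyloxy)benzaldehyde
Product: 3 [3-methoxy-4-(triisopropylsilyloxy)phenyl]methanol
Conditions: NaBH4, MeOH, 0 °C
Reagents that add atoms: none
Why: Borohydride reduction of an aromatic aldehyde, to which the aryl silyl ether is inert.

Step 3
Reactants: 2 3-methoxy-4-(triisopropylsilyloxy)benzaldehyde
Product: 4 3-methoxy-4-(triisopropylsilyloxy)benzaldehyde dimethyl acetal
Conditions: HC(OMe)3, pyridinium p-toluenesulfonate (cat.), MeOH, rt
Reagents that add atoms: trimethyl orthoformate, COC(OC)OC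
Why: Acid-catalysed acetalisation driven by the orthoester, mild enough for the aryl silyl ether.

Step 4
Reactants: 5 5-iodovanillin; 3 [3-methoxy-4-(triisopropylsilyloxy)phenyl]methanol
Product: 6 3-iodo-5-methoxy-4-(ArG-methoxy)benzaldehyde
Conditions: PPh3, DIAD, THF, 0 °C to rt
Reagents that add atoms: none
Why: Mitsunobu etherification, in which the acidic phenol of 5 (para to CHO, ortho to iodine) is a good pronucleophile, the electron-rich primary benzylic alcohol a good partner, and the neutral medium avoids the silyl transfer that carbonate bases could cause.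

Step 5
Reactants: 6 3-iodo-5-methoxy-4-(ArG-methoxy)benzaldehyde; 7 ethyl diazoacetate
Product: 8 ethyl 2-diazo-2-[5-formyl-3-methoxy-2-(ArG-methoxy)phenyl]acetate
Conditions: Pd(PPh3)4 (5 mol %), Ag2CO3, Et3N, PhMe, rt
Reagents that add atoms: none
Why: Palladium-catalysed cross-coupling of an aryl iodide with the C–H bond of an acceptor diazo compound, which starts at zerovalent palladium and keeps the diazo group because deprotonation and reductive elimination outrun loss of nitrogen at room temperature.

Step 6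
Reactants: 8 ethyl 2-diazo-2-[5-formyl-3-methoxy-2-(ArG-methoxy)phenyl]acetate
Product: 9 ethyl (2S,3R)-5-formyl-7-methoxy-2-ArG-2,3-dihydro-1-benzofuran-3-carboxylate (2,3-cis)
Conditions: Rh2(R-PTTL)4 (1 mol %), PhMe (dilute), −60 °C
Reagents that add atoms: none
Why: Intramolecular 1,5 C–H insertion of a donor/acceptor dirhodium carbenoid into the ether CH2 activated by oxygen and the electron-rich aryl group, a reaction type known to give cis-2-aryl-2,3-dihydrobenzofuran-3-carboxylates, the concerted insertion inside the chiral ligand pocket setting C2' and C3' together (kinetic cis, enantioface chosen by the catalyst) and closing ring C faster than the remote aldehyde can intercept the carbenoid.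

Step 7
Reactants: 9 ethyl (2S,3R)-5-formyl-7-methoxy-2-ArG-2,3-dihydro-1-benzofuran-3-carboxylate
Product: 10 [(2S,3S)-7-methoxy-2-ArG-2,3-dihydro-1-benzofuran-3,5-diyl]dimethanol (2,3-cis)
Conditions: i-Bu2AlH (excess), CH2Cl2, −78 to 0 °C; aq. potassium sodium tartrate
Reagents that add atoms: none
Why: Hydride reduction of ester and aldehyde with a non-basic aluminium hydride at low temperature, so that the epimerisable C3' centre alpha to the ester becomes a configurationally safe CH–CH2OH before it can drift to trans (the descriptor changes from R to S only through the priority rules).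

Step 8
Reactants: 10 [(2S,3S)-7-methoxy-2-ArG-2,3-dihydro-1-benzofuran-3,5-diyl]dimethanol
Product: 11 (2S,3S)-3-(hydroxymethyl)-7-methoxy-2-ArG-2,3-dihydro-1-benzofuran-5-carbaldehyde
Conditions: MnO2, CH2Cl2, rt
Reagents that add atoms: none
Why: Chemoselective MnO2 oxidation, which takes the benzylic alcohol and leaves the saturated primary alcohol untouched.

Step 9
Reactants: 11 (2S,3S)-3-(hydroxymethyl)-7-methoxy-2-ArG-2,3-dihydro-1-benzofuran-5-carbaldehyde
Product: 12 Bzf–CHO, (2S,3S)-7-methoxy-2-ArG-3-(triisopropylsilyloxymethyl)-2,3-dihydro-1-benzofuran-5-carbaldehyde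
Conditions: TIPSCl, imidazole, DMAP (cat.), DMF, rt
Reagents that add atoms: chlorotriisopropylsilane, CC(C)[Si](Cl)(C(C)C)C(C)C
Why: Silylation of the only free alcohol, needed so that the alcohol freed in step 13 is the only one present in step 14.

Step 10
Reactants: 13 (E)-4-bromobut-2-enoic acid; 14 2,10-camphorsultam (appropriate hand)
Product: 16 N-[(E)-4-bromobut-2-enoyl]-2,10-camphorsultam, via (E)-4-bromobut-2-enoyl chloride 15 (not isolated)
Conditions: (COCl)2, DMF (cat.), CH2Cl2, 0 °C to rt, evaporate; 14, NaH, PhMe, 0 °C to rt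
Reagents that add atoms: none
Why: N-acylation of the deprotonated sultam by the acid chloride, which is far faster than displacement of the allylic bromide.

Step 11
Reactants: 12 Bzf–CHO; 16 N-[(E)-4-bromobut-2-enoyl]-2,10-camphorsultam
Product: 17 N-{(E)-3-[3-Bzf-oxiran-2-yl]prop-2-enoyl}-2,10-camphorsultam (mixture of oxirane stereoisomers)
Conditions: LiN(SiMe3)2 added to 12 + 16, THF, −78 to 0 °C
Reagents that add atoms: none
Why: Vinylogous Darzens condensation, in which the bromodienolate adds reversibly to the non-enolisable aldehyde and only the gamma-aldolate is drained by 3-exo-tet displacement of bromide (C4–C6, then O5–C6), the configuration at the two oxirane carbons being of no consequence because step 12 erases it.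

Step 12
Reactants: 17 N-{(E)-3-[3-Bzf-oxiran-2-yl]prop-2-enoyl}-2,10-camphorsultam
Product: 19 N-{[(2S,3R)-2-Bzf-2,3-dihydrofuran-3-yl]carbonyl}-2,10-camphorsultam (2,3-cis), via carbonyl ylide 18 (not isolated)
Conditions: PhMe (dilute), sealed silanised tube, 180 °C
Reagents that add atoms: none
Why: Heat breaks the oxirane C4–C6 bond in a conrotatory opening, helped by the push of the 4-alkoxy-3-methoxyaryl group on C4 and the pull of the enoyl group on C6, to give the flat carbonyl ylide 18, and all oxirane stereoisomers of 17 drain through the one rotamer that has the aryl group outside and the enoyl arm inside. The five-atom, six-electron array C4–O5–C6–C6a=C3a then closes by a disrotatory 1,5-electrocyclisation (formally 5-endo-trig at the enoyl alpha-carbon), which makes the C4–C3a bond and turns the three-membered ring C4–O5–C6 into five-membered ring B with a C6=C6a enol ether; this is the known vinyloxirane to 2,3-dihydrofuran rearrangement of 5-aryl-4,5-epoxypent-2-enoyl compounds. Aryl and acyl groups both sit on the outside of the U-shaped array, so disrotation places them cis, which is the contra-thermodynamic C4/C3a relation of the target. The absolute sense cannot come from the oxirane, since 18 is planar; it comes from the appropriate sultam enantiomer, which in its usual conformation (C=O anti to SO2, enoyl s-cis) shields one face of the alpha-carbon so that C4 bonds to its Si face, and the minor (2R,3S) isomer differs right next to the auxiliary and should be removable by chromatography or crystallisation. The step needs C–C rather than C–O cleavage of the oxirane, closure within the molecule rather than cycloaddition between molecules, and no cis-to-trans leakage; the donor/acceptor substitution of the C4–C6 bond, high dilution, and an acid-free, base-free medium stopped at full conversion secure these.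

Step 13
Reactants: 19 N-{[(2S,3R)-2-Bzf-2,3-dihydrofuran-3-yl]carbonyl}-2,10-camphorsultam
Product: 20 [(2S,3S)-2-Bzf-2,3-dihydrofuran-3-yl]methanol (2,3-cis)
Conditions: LiAlH4, THF, 0 °C; basic aqueous work-up
Reagents that add atoms: none
Why: Reductive cleavage of the N-acyl sultam by LiAlH4, faster than enolisation so that C3a keeps its configuration, with the enol ether and silyl ethers inert and the auxiliary recovered.

Step 14
Reactants: 20 [(2S,3S)-2-Bzf-2,3-dihydrofuran-3-yl]methanol; 4 3-methoxy-4-(triisopropylsilyloxy)benzaldehyde dimethyl acetal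
Product: 21 (1S,3aS,4S,6aR)-1-ArG-4-Bzf-6-methoxytetrahydro-1H,3H-furo[3,4-c]furan (endo,endo; 6-methoxy exo)
Conditions: TMSOTf (0.2 equiv), CH2Cl2, 4 Å sieves, −78 °C; Et3N quench at −78 °C
Reagents that add atoms: none
Why: Acetal exchange gives an E-oxocarbenium ion tethered through O2–C3 to the face of ring B that carries the aryl group, the nucleophilic enol ether carbon C6a attacks it (intramolecular Mukaiyama/Prins-type closure of ring A, 5-endo at the C=O+ bond), the tether enforces the cis fusion at C6a, the compact transition state known for this dihydrofuran template places the C1 aryl group endo under kinetic control, and methanol caps the C6 oxocarbenium ion from the convex face.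

Step 15
Reactants: 21 (1S,3aS,4S,6aR)-1-ArG-4-Bzf-6-methoxytetrahydro-1H,3H-furo[3,4-c]furan
Product: 22 (1S,3aS,4S,6aS)-1-ArG-4-Bzf-tetrahydro-1H,3H-furo[3,4-c]furan (tris-TIPS ether of the target)
Conditions: Et3SiH, BF3·OEt2, CH2Cl2, −78 to −40 °C; Et3N, aq. NaHCO3
Reagents that add atoms: none
Why: Ionic hydrogenation of the acetal through the C6 oxocarbenium ion, known on endo,endo furofuran acetals, the low temperature keeping the benzylic C–O bonds at C1, C4 and C2' from ionising and leaking to the exo or trans isomers.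

Step 16
Reactants: 22 tris-TIPS ether of the target
Product: 23 target, 4-{(1S,3aS,4S,6aS)-4-[(2S,3S)-2-(4-hydroxy-3-methoxyphenyl)-3-(hydroxymethyl)-7-methoxy-2,3-dihydro-1-benzofuran-5-yl]tetrahydro-1H,3H-furo[3,4-c]furan-1-yl}-2-methoxyphenol
Conditions: Bu4NF, AcOH (1:1, excess), THF, 0 °C to rt
Reagents that add atoms: none
Why: Fluoride cleavage of all three Si–O bonds in one operation, the acetic acid buffer keeping the phenoxide concentration low so that no quinone methide opening can epimerise C1, C4 or C2'.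

Compound list
1 | vanillin | COc1cc(C=O)ccc1O | starting material
2 | 3-methoxy-4-(triisopropylsilyloxy)benzaldehyde | COc1cc(C=O)ccc1O[Si](C(C)C)(C(C)C)C(C)C | intermediate
3 | [3-methoxy-4-(triisopropylsilyloxy)phenyl]methanol | COc1cc(CO)ccc1O[Si](C(C)C)(C(C)C)C(C)C | intermediate
4 | 3-methoxy-4-(triisopropylsilyloxy)benzaldehyde dimethyl acetal | COc1cc(C(OC)OC)ccc1O[Si](C(C)C)(C(C)C)C(C)C | intermediate
5 | 5-iodovanillin (4-hydroxy-3-iodo-5-methoxybenzaldehyde) | COc1cc(C=O)cc(I)c1O | starting material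
6 | 3-iodo-5-methoxy-4-{[3-methoxy-4-(triisopropylsilyloxy)benzyl]oxy}benzaldehyde | COc1cc(C=O)cc(I)c1OCc1ccc(O[Si](C(C)C)(C(C)C)C(C)C)c(OC)c1 | intermediate
7 | ethyl diazoacetate | CCOC(=O)C=[N+]=[N-] | starting material
8 | ethyl 2-diazo-2-(5-formyl-3-methoxy-2-{[3-methoxy-4-(triisopropylsilyloxy)benzyl]oxy}phenyl)acetate | CCOC(=O)C(=[N+]=[N-])c1cc(C=O)cc(OC)c1OCc1ccc(O[Si](C(C)C)(C(C)C)C(C)C)c(OC)c1 | intermediate
9 | ethyl (2S,3R)-5-formyl-7-methoxy-2-[3-methoxy-4-(triisopropylsilyloxy)phenyl]-2,3-dihydro-1-benzofuran-3-carboxylate (cis) | O=Cc1cc(OC)c2c(c1)[C@@H](C(=O)OCC)[C@@H](c1ccc(O[Si](C(C)C)(C(C)C)C(C)C)c(OC)c1)O2 | intermediate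
10 | [(2S,3S)-7-methoxy-2-[3-methoxy-4-(triisopropylsilyloxy)phenyl]-2,3-dihydro-1-benzofuran-3,5-diyl]dimethanol (cis) | OCc1cc(OC)c2c(c1)[C@@H](CO)[C@@H](c1ccc(O[Si](C(C)C)(C(C)C)C(C)C)c(OC)c1)O2 | intermediate
11 | (2S,3S)-3-(hydroxymethyl)-7-methoxy-2-[3-methoxy-4-(triisopropylsilyloxy)phenyl]-2,3-dihydro-1-benzofuran-5-carbaldehyde (cis) | O=Cc1cc(OC)c2c(c1)[C@@H](CO)[C@@H](c1ccc(O[Si](C(C)C)(C(C)C)C(C)C)c(OC)c1)O2 | intermediate
12 | Bzf–CHO, (2S,3S)-7-methoxy-2-[3-methoxy-4-(triisopropylsilyloxy)phenyl]-3-(triisopropylsilyloxymethyl)-2,3-dihydro-1-benzofuran-5-carbaldehyde (cis) | O=Cc1cc(OC)c2c(c1)[C@@H](CO[Si](C(C)C)(C(C)C)C(C)C)[C@@H](c1ccc(O[Si](C(C)C)(C(C)C)C(C)C)c(OC)c1)O2 | intermediate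
13 | (E)-4-bromobut-2-enoic acid | OC(=O)/C=C/CBr | starting material
14 | 2,10-camphorsultam (one enantiomer; its configuration is not encoded in any SMILES) | CC1(C)C2CCC13CS(=O)(=O)NC3C2 | starting material
15 | (E)-4-bromobut-2-enoyl chloride | ClC(=O)/C=C/CBr | intermediate
16 | N-[(E)-4-bromobut-2-enoyl]-2,10-camphorsultam | CC1(C)C2CCC13CS(=O)(=O)N(C(=O)/C=C/CBr)C3C2 | intermediate
17 | N-{(E)-3-[3-Bzf-oxiran-2-yl]prop-2-enoyl}-2,10-camphorsultam (oxirane carbons: mixture, left open) | CC1(C)C2CCC13CS(=O)(=O)N(C(=O)/C=C/C5OC5c6cc(OC)c7c(c6)[C@@H](CO[Si](C(C)C)(C(C)C)C(C)C)[C@@H](c6ccc(O[Si](C(C)C)(C(C)C)C(C)C)c(OC)c6)O7)C3C2 | intermediate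
18 | carbonyl ylide from C4–C6 cleavage of 17 | CC1(C)C2CCC13CS(=O)(=O)N(C(=O)/C=C/[CH-][O+]=Cc6cc(OC)c7c(c6)[C@@H](CO[Si](C(C)C)(C(C)C)C(C)C)[C@@H](c6ccc(O[Si](C(C)C)(C(C)C)C(C)C)c(OC)c6)O7)C3C2 | intermediate
19 | N-{[(2S,3R)-2-Bzf-2,3-dihydrofuran-3-yl]carbonyl}-2,10-camphorsultam (cis) | CC1(C)C2CCC13CS(=O)(=O)N(C(=O)[C@@H]5C=CO[C@@H]5c6cc(OC)c7c(c6)[C@@H](CO[Si](C(C)C)(C(C)C)C(C)C)[C@@H](c6ccc(O[Si](C(C)C)(C(C)C)C(C)C)c(OC)c6)O7)C3C2 | intermediate
20 | [(2S,3S)-2-Bzf-2,3-dihydrofuran-3-yl]methanol (cis) | OC[C@@H]1C=CO[C@@H]1c3cc(OC)c4c(c3)[C@@H](CO[Si](C(C)C)(C(C)C)C(C)C)[C@@H](c3ccc(O[Si](C(C)C)(C(C)C)C(C)C)c(OC)c3)O4 | intermediate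
21 | (1S,3aS,4S,6aR)-1-ArG-4-Bzf-6-methoxytetrahydro-1H,3H-furo[3,4-c]furan (endo,endo; exo-methoxy) | COc1cc([C@H]2OC[C@@H]3[C@H]2[C@@H](OC)O[C@@H]3c4cc(OC)c5c(c4)[C@@H](CO[Si](C(C)C)(C(C)C)C(C)C)[C@@H](c4ccc(O[Si](C(C)C)(C(C)C)C(C)C)c(OC)c4)O5)ccc1O[Si](C(C)C)(C(C)C)C(C)C | intermediate
22 | (1S,3aS,4S,6aS)-1-ArG-4-Bzf-tetrahydro-1H,3H-furo[3,4-c]furan (tris-TIPS ether of the target) | COc1cc([C@H]2OC[C@@H]3[C@H]2CO[C@@H]3c4cc(OC)c5c(c4)[C@@H](CO[Si](C(C)C)(C(C)C)C(C)C)[C@@H](c4ccc(O[Si](C(C)C)(C(C)C)C(C)C)c(OC)c4)O5)ccc1O[Si](C(C)C)(C(C)C)C(C)C | intermediate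
23 | CNP0303197.1 | COc1cc([C@H]2OC[C@@H]3[C@H]2CO[C@@H]3c2cc(OC)c3c(c2)[C@@H](CO)[C@@H](c2ccc(O)c(OC)c2)O3)ccc1O | target

Total step count: 16. Longest linear sequence: 14 (steps 1, 2, 4–9, 11–16).

Steps most likely to fail

Step 12. The temperature needed for C–C cleavage may erode the facial bias of the auxiliary, giving poor facial selectivity in the ring closure. The fallback takes stereocontrol out of the pericyclic event and separates the isomers afterwards. It sets out from 12 and comes back at 20.
- Aldehyde 12 is condensed with methyl (E)-4-bromobut-2-enoate (LiN(SiMe3)2, THF, −78 °C) to methyl (E)-3-(3-Bzf-oxiran-2-yl)prop-2-enoate F1.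
- Heated as in step 12, this should give the two cis esters, methyl (2S,3R)-2-Bzf-2,3-dihydrofuran-3-carboxylate F2 and methyl (2R,3S)-2-Bzf-2,3-dihydrofuran-3-carboxylate F3.
- i-Bu2AlH reduces the pair to 20 and [(2R,3R)-2-Bzf-2,3-dihydrofuran-3-yl]methanol F4.
- A lipase (Burkholderia cepacia lipase, vinyl acetate, t-BuOMe) is a known way to part primary alcohols that differ at the neighbouring carbon. It is chosen by screening so that it converts the unwanted partner into [(2R,3R)-2-Bzf-2,3-dihydrofuran-3-yl]methyl acetate F5. Chromatography then delivers 20.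

Step 11. The bromodienolate may attack through its alpha-carbon or alkylate itself, or the base or aldolate may attack the imide carbonyl with loss of the auxiliary. The fallback replaces the halohydrin route by a sulfur ylide epoxidation. It sets out from 16 and comes back at 17.
- Compound 16 alkylates tetrahydrothiophene (acetone, rt) to give 1-[(E)-4-oxo-4-(2,10-camphorsultam-N-yl)but-2-enyl]tetrahydrothiophenium bromide F6.
- With Cs2CO3 in MeCN at rt, the stabilised allylic ylide adds to 12 and closes to 17 with loss of the sulfide. Neither a strong base nor a free bromodienolate is present.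

Step 5. Oxidative addition may be slow beside the bulky ether, the base may induce addition of the diazoester to the free aldehyde, or nitrogen may be lost at palladium. The fallback installs carbon first and the diazo group second. It sets out from 6 and comes back at 8.
- A Migita–Stille coupling of 6 with ethyl (tributylstannyl)acetate (PdCl2[P(o-tolyl)3]2, ZnBr2, DMF, 80 °C; neutral, aldehyde tolerated) gives ethyl 2-[5-formyl-3-methoxy-2-(ArG-methoxy)phenyl]acetate F7.
- Regitz diazo transfer (4-acetamidobenzenesulfonyl azide, DBU, MeCN, 0 °C) then gives 8.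

Further compounds
F1 | step 12 | methyl (E)-3-(3-Bzf-oxiran-2-yl)prop-2-enoate (oxirane carbons left open) | COC(=O)/C=C/C1OC1c3cc(OC)c4c(c3)[C@@H](CO[Si](C(C)C)(C(C)C)C(C)C)[C@@H](c3ccc(O[Si](C(C)C)(C(C)C)C(C)C)c(OC)c3)O4
F2 | step 12 | methyl (2S,3R)-2-Bzf-2,3-dihydrofuran-3-carboxylate (cis) | COC(=O)[C@@H]1C=CO[C@@H]1c3cc(OC)c4c(c3)[C@@H](CO[Si](C(C)C)(C(C)C)C(C)C)[C@@H](c3ccc(O[Si](C(C)C)(C(C)C)C(C)C)c(OC)c3)O4
F3 | step 12 | methyl (2R,3S)-2-Bzf-2,3-dihydrofuran-3-carboxylate (cis) | COC(=O)[C@H]1C=CO[C@H]1c3cc(OC)c4c(c3)[C@@H](CO[Si](C(C)C)(C(C)C)C(C)C)[C@@H](c3ccc(O[Si](C(C)C)(C(C)C)C(C)C)c(OC)c3)O4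
F4 | step 12 | [(2R,3R)-2-Bzf-2,3-dihydrofuran-3-yl]methanol (cis) | OC[C@H]1C=CO[C@H]1c3cc(OC)c4c(c3)[C@@H](CO[Si](C(C)C)(C(C)C)C(C)C)[C@@H](c3ccc(O[Si](C(C)C)(C(C)C)C(C)C)c(OC)c3)O4
F5 | step 12 | [(2R,3R)-2-Bzf-2,3-dihydrofuran-3-yl]methyl acetate (cis) | CC(=O)OC[C@H]1C=CO[C@H]1c3cc(OC)c4c(c3)[C@@H](CO[Si](C(C)C)(C(C)C)C(C)C)[C@@H](c3ccc(O[Si](C(C)C)(C(C)C)C(C)C)c(OC)c3)O4
F6 | step 11 | 1-[(E)-4-oxo-4-(2,10-camphorsultam-N-yl)but-2-enyl]tetrahydrothiophenium bromide | CC1(C)C2CCC13CS(=O)(=O)N(C(=O)/C=C/C[S+]4CCCC4)C3C2.[Br-]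
F7 | step 5 | ethyl 2-(5-formyl-3-methoxy-2-{[3-methoxy-4-(triisopropylsilyloxy)benzyl]oxy}phenyl)acetate | CCOC(=O)Cc1cc(C=O)cc(OC)c1OCc1ccc(O[Si](C(C)C)(C(C)C)C(C)C)c(OC)c1
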